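**Retrosynthetic overview**
1. 20 ⇐ 19 by oxidative removal of a PMB ether as the last step. 19 ⇐ epoxy alcohol 17 + pentanoyl chloride 18 (ester bond).
2. 17 ⇐ 2-arylallyl alcohol 16 by Sharpless asymmetric epoxidation, which sets the only stereocentre. The phenol isobutyrate is already in place, so a free ortho-phenol never meets the benzylic oxirane.
3. 16 ⇐ 11 by a protecting-group relay (TBDPS on, THP off, isobutyrate on with 14, TBDPS off). 11 ⇐ acrylate 10 by iBu2AlH reduction.
4. Key carbon–carbon bond: 10 ⇐ aryl acetate 7 + formaldehyde 8 (intermolecular aldol addition, then loss of water). 7 ⇐ aryl bromide 4 + zinc enolate 6 made from 5. 4 ⇐ 1.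
5. Rings: the benzene ring is bought with 1. The oxirane is the only ring built (step 11).

Assumption: the tetrahydropyranyl acetal carbon (2–4, 7, 9–12, F1, F2) and the benzylic carbon of 9, F1 and F2 are racemic and drawn without descriptors, all are gone before step 11, and paraformaldehyde is entered as its monomer.

**Step 1**
Reactants: 1 methyl 4-bromo-3-hydroxybenzoate
Product: 2 methyl 4-bromo-3-(tetrahydro-2H-pyran-2-yloxy)benzoate
Conditions: 3,4-dihydro-2H-pyran (2 equiv), pyridinium p-toluenesulfonate (10 mol%), CH2Cl2, rt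
Reagents that add atoms: 3,4-dihydro-2H-pyran, C1=COCCC1
Why: Acid-catalysed addition of the phenol to the enol ether (THP acetal formation) masks the acidic OH with a group that tolerates hydride, NaH, organozinc and carbonate yet leaves later under very mild acid.

**Step 2**
Reactants: 2 methyl 4-bromo-3-(tetrahydro-2H-pyran-2-yloxy)benzoate
Product: 3 [4-bromo-3-(tetrahydro-2H-pyran-2-yloxy)phenyl]methanol
Conditions: LiAlH4 (1.0 equiv), THF, 0 °C
Reagents that add atoms: none
Why: Hydride reduction of the ester is fast at 0 °C, where the aryl bromide and the acetal are inert.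

**Step 3**
Reactants: 3 [4-bromo-3-(tetrahydro-2H-pyran-2-yloxy)phenyl]methanol
Product: 4 2-(2-bromo-5-{[(4-methoxybenzyl)oxy]methyl}phenoxy)tetrahydro-2H-pyran
Conditions: NaH (1.3 equiv), 4-methoxybenzyl chloride (1.2 equiv), Bu4NI (5 mol%), THF/DMF, 0 °C to rt
Reagents that add atoms: 4-methoxybenzyl chloride, COc1ccc(CCl)cc1
Why: Williamson ether synthesis on the primary alkoxide installs a PMB ether that survives every later step and can be removed at the end oxidatively at neutral pH.

**Step 4**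
Reactants: 4 2-(2-bromo-5-{[(4-methoxybenzyl)oxy]methyl}phenoxy)tetrahydro-2H-pyran; 5 tert-butyl bromoacetate
Product: 7 tert-butyl 2-[4-{[(4-methoxybenzyl)oxy]methyl}-2-(tetrahydro-2H-pyran-2-yloxy)phenyl]acetate, via Reformatsky zinc reagent 6 (not isolated)
Conditions: Zn dust (Me3SiCl-activated), 5 (1.8 equiv), THF, 45 °C; then 4, Pd2(dba)3 (2 mol%), XPhos (8 mol%), THF, 65 °C
Reagents that add atoms: tert-butyl bromoacetate (5), CC(C)(C)OC(=O)CBr
Why: In this Negishi-type coupling of a Reformatsky reagent (palladium-catalysed ester α-arylation), zerovalent palladium carrying bulky XPhos inserts into the hindered electron-rich carbon–bromine bond, and the weakly basic zinc enolate transmetalates without touching acetal or ethers.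

**Step 5 (key step)**
Reactants: 7 tert-butyl 2-[4-{[(4-methoxybenzyl)oxy]methyl}-2-(tetrahydro-2H-pyran-2-yloxy)phenyl]acetate; 8 formaldehyde (charged as paraformaldehyde)
Product: 10 tert-butyl 2-[4-{[(4-methoxybenzyl)oxy]methyl}-2-(tetrahydro-2H-pyran-2-yloxy)phenyl]prop-2-enoate, via aldol adduct 9 (not isolated)
Conditions: (CH2O)n (4 equiv), K2CO3 (2.5 equiv), Bu4NI (10 mol%), toluene, 85 °C
Reagents that add atoms: formaldehyde (8, from paraformaldehyde), C=O
Why: In this intermolecular crossed aldol condensation the aryl-stabilised ester enolate adds to non-enolisable formaldehyde, and β-hydroxy ester 9 loses water by E1cB to the conjugated 2-arylacrylate, forming the bond to the carbon that becomes the oxirane CH2.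

**Step 6**
Reactants: 10 tert-butyl 2-[4-{[(4-methoxybenzyl)oxy]methyl}-2-(tetrahydro-2H-pyran-2-yloxy)phenyl]prop-2-enoate
Product: 11 2-[4-{[(4-methoxybenzyl)oxy]methyl}-2-(tetrahydro-2H-pyran-2-yloxy)phenyl]prop-2-en-1-ol
Conditions: iBu2AlH (2.6 equiv), CH2Cl2, −78 to −20 °C; aq. potassium sodium tartrate
Reagents that add atoms: none
Why: 1,2-Reduction of the enoate by iBu2AlH at low temperature gives the allylic alcohol without conjugate reduction and leaves acetal and ethers alone.

**Step 7**
Reactants: 11 2-[4-{[(4-methoxybenzyl)oxy]methyl}-2-(tetrahydro-2H-pyran-2-yloxy)phenyl]prop-2-en-1-ol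
Product: 12 tert-butyl({2-[4-{[(4-methoxybenzyl)oxy]methyl}-2-(tetrahydro-2H-pyran-2-yloxy)phenyl]prop-2-en-1-yl}oxy)diphenylsilane
Conditions: tBuPh2SiCl (1.1 equiv), imidazole (2.2 equiv), DMF, rt
Reagents that add atoms: tert-butyl(chloro)diphenylsilane, CC(C)(C)[Si](Cl)(c1ccccc1)c1ccccc1
Why: Imidazole-promoted O-silylation parks the primary allylic OH under the acid-stable TBDPS group, so that later only the phenol can be acylated.

**Step 8**
Reactants: 12 tert-butyl({2-[4-{[(4-methoxybenzyl)oxy]methyl}-2-(tetrahydro-2H-pyran-2-yloxy)phenyl]prop-2-en-1-yl}oxy)diphenylsilane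
Product: 13 2-{3-[(tert-butyldiphenylsilyl)oxy]prop-1-en-2-yl}-5-{[(4-methoxybenzyl)oxy]methyl}phenol
Conditions: pyridinium p-toluenesulfonate (20 mol%), MeOH/THF 3:1, 40 °C
Reagents that add atoms: none
Why: Acid-catalysed transacetalisation cleaves the aryl THP acetal (phenol is a good leaving group) under an acid too weak to protonate the styrene or to touch TBDPS and PMB.

**Step 9**
Reactants: 13 2-{3-[(tert-butyldiphenylsilyl)oxy]prop-1-en-2-yl}-5-{[(4-methoxybenzyl)oxy]methyl}phenol; 14 isobutyryl chloride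
Product: 15 2-{3-[(tert-butyldiphenylsilyl)oxy]prop-1-en-2-yl}-5-{[(4-methoxybenzyl)oxy]methyl}phenyl 2-methylpropanoate
Conditions: 14 (1.2 equiv), Et3N (1.6 equiv), 4-(dimethylamino)pyridine (5 mol%), CH2Cl2, 0 °C
Reagents that add atoms: isobutyryl chloride (14), CC(C)C(=O)Cl
Why: Nucleophilic acyl substitution on the only free OH installs the aryl ester before the oxirane exists, because a free ortho-phenolate would open the benzylic epoxide through an ortho-quinone methide or by cyclisation to a dihydrobenzofuran.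

**Step 10**
Reactants: 15 2-{3-[(tert-butyldiphenylsilyl)oxy]prop-1-en-2-yl}-5-{[(4-methoxybenzyl)oxy]methyl}phenyl 2-methylpropanoate
Product: 16 2-(3-hydroxyprop-1-en-2-yl)-5-{[(4-methoxybenzyl)oxy]methyl}phenyl 2-methylpropanoate
Conditions: HF·pyridine, pyridine, THF, 0 °C to rt (polypropylene flask)
Reagents that add atoms: none
Why: Fluoride-driven desilylation in a weakly acidic, non-basic medium frees the allylic alcohol without cleaving or migrating the aryl ester and without harming the PMB ether.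

**Step 11**
Reactants: 16 2-(3-hydroxyprop-1-en-2-yl)-5-{[(4-methoxybenzyl)oxy]methyl}phenyl 2-methylpropanoate
Product: 17 2-[(2S)-2-(hydroxymethyl)oxiran-2-yl]-5-{[(4-methoxybenzyl)oxy]methyl}phenyl 2-methylpropanoate
Conditions: Ti(OiPr)4 (10 mol%), (+)-diisopropyl (2R,3R)-tartrate (14 mol%), tBuOOH (2 equiv, in decane), 4 Å molecular sieves, CH2Cl2, −20 °C
Reagents that add atoms: tert-butyl hydroperoxide, CC(C)(C)OO
Why: In the Sharpless asymmetric epoxidation the allylic alkoxide and the peroxide bind to the tetravalent titanium–tartrate complex, and oxygen goes to one enantiotopic face; with the natural (2R,3R)-tartrate this is the face that turns allyl and methallyl alcohol into (S)-glycidol and (S)-2-methylglycidol, so with aryl as the lowest-ranked group the product is the (S)-epoxy alcohol.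

**Step 12**
Reactants: 17 2-[(2S)-2-(hydroxymethyl)oxiran-2-yl]-5-{[(4-methoxybenzyl)oxy]methyl}phenyl 2-methylpropanoate; 18 pentanoyl chloride
Product: 19 [(2R)-2-(4-{[(4-methoxybenzyl)oxy]methyl}-2-[(2-methylpropanoyl)oxy]phenyl)oxiran-2-yl]methyl pentanoate
Conditions: 18 (1.2 equiv), Et3N (1.6 equiv), 4-(dimethylamino)pyridine (5 mol%), CH2Cl2, −10 to 0 °C
Reagents that add atoms: pentanoyl chloride (18), CCCCC(=O)Cl
Why: Fast O-acylation of the primary alcohol leaves the stereocentre untouched, and the descriptor changes from S to R only because CH2OC(O)Bu now outranks the ring CH2.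

**Step 13**
Reactants: 19 [(2R)-2-(4-{[(4-methoxybenzyl)oxy]methyl}-2-[(2-methylpropanoyl)oxy]phenyl)oxiran-2-yl]methyl pentanoate
Product: 20 [(2R)-2-{4-(hydroxymethyl)-2-[(2-methylpropanoyl)oxy]phenyl}oxiran-2-yl]methyl pentanoate (CNP0243215.1)
Conditions: DDQ (1.4 equiv), CH2Cl2/pH 7 phosphate buffer 10:1, 0 °C
Reagents that add atoms: none
Why: In this oxidative PMB cleavage DDQ takes hydride only from the electron-rich 4-methoxybenzyl position and water hydrolyses the oxocarbenium ion, a neutral buffered process that spares both esters, the oxirane and its stereocentre.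

**Compound list**
1 | methyl 4-bromo-3-hydroxybenzoate | COC(=O)c1ccc(Br)c(O)c1 | starting material
2 | methyl 4-bromo-3-(tetrahydro-2H-pyran-2-yloxy)benzoate | COC(=O)c1ccc(Br)c(OC2CCCCO2)c1 | intermediate
3 | [4-bromo-3-(tetrahydro-2H-pyran-2-yloxy)phenyl]methanol | OCc1ccc(Br)c(OC2CCCCO2)c1 | intermediate
4 | 2-(2-bromo-5-{[(4-methoxybenzyl)oxy]methyl}phenoxy)tetrahydro-2H-pyran | COc1ccc(COCc2ccc(Br)c(OC3CCCCO3)c2)cc1 | intermediate
5 | tert-butyl bromoacetate | CC(C)(C)OC(=O)CBr | starting material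
6 | (2-tert-butoxy-2-oxoethyl)zinc bromide (Reformatsky reagent, not isolated) | CC(C)(C)OC(=O)C[Zn]Br | intermediate
7 | tert-butyl 2-[4-{[(4-methoxybenzyl)oxy]methyl}-2-(tetrahydro-2H-pyran-2-yloxy)phenyl]acetate | CC(C)(C)OC(=O)Cc1ccc(COCc2ccc(OC)cc2)cc1OC1CCCCO1 | intermediate
8 | formaldehyde (charged as paraformaldehyde) | C=O | starting material
9 | tert-butyl 3-hydroxy-2-[4-{[(4-methoxybenzyl)oxy]methyl}-2-(tetrahydro-2H-pyran-2-yloxy)phenyl]propanoate (aldol adduct, not isolated) | CC(C)(C)OC(=O)C(CO)c1ccc(COCc2ccc(OC)cc2)cc1OC1CCCCO1 | intermediate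
10 | tert-butyl 2-[4-{[(4-methoxybenzyl)oxy]methyl}-2-(tetrahydro-2H-pyran-2-yloxy)phenyl]prop-2-enoate | C=C(C(=O)OC(C)(C)C)c1ccc(COCc2ccc(OC)cc2)cc1OC1CCCCO1 | intermediate
11 | 2-[4-{[(4-methoxybenzyl)oxy]methyl}-2-(tetrahydro-2H-pyran-2-yloxy)phenyl]prop-2-en-1-ol | C=C(CO)c1ccc(COCc2ccc(OC)cc2)cc1OC1CCCCO1 | intermediate
12 | tert-butyl({2-[4-{[(4-methoxybenzyl)oxy]methyl}-2-(tetrahydro-2H-pyran-2-yloxy)phenyl]prop-2-en-1-yl}oxy)diphenylsilane | C=C(CO[Si](c1ccccc1)(c1ccccc1)C(C)(C)C)c1ccc(COCc2ccc(OC)cc2)cc1OC1CCCCO1 | intermediate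
13 | 2-{3-[(tert-butyldiphenylsilyl)oxy]prop-1-en-2-yl}-5-{[(4-methoxybenzyl)oxy]methyl}phenol | C=C(CO[Si](c1ccccc1)(c1ccccc1)C(C)(C)C)c1ccc(COCc2ccc(OC)cc2)cc1O | intermediate
14 | isobutyryl chloride | CC(C)C(=O)Cl | starting material
15 | 2-{3-[(tert-butyldiphenylsilyl)oxy]prop-1-en-2-yl}-5-{[(4-methoxybenzyl)oxy]methyl}phenyl 2-methylpropanoate | C=C(CO[Si](c1ccccc1)(c1ccccc1)C(C)(C)C)c1ccc(COCc2ccc(OC)cc2)cc1OC(=O)C(C)C | intermediate
16 | 2-(3-hydroxyprop-1-en-2-yl)-5-{[(4-methoxybenzyl)oxy]methyl}phenyl 2-methylpropanoate | C=C(CO)c1ccc(COCc2ccc(OC)cc2)cc1OC(=O)C(C)C | intermediate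
17 | 2-[(2S)-2-(hydroxymethyl)oxiran-2-yl]-5-{[(4-methoxybenzyl)oxy]methyl}phenyl 2-methylpropanoate | OC[C@@]1(c2ccc(COCc3ccc(OC)cc3)cc2OC(=O)C(C)C)CO1 | intermediate
18 | pentanoyl chloride | CCCCC(=O)Cl | starting material
19 | [(2R)-2-(4-{[(4-methoxybenzyl)oxy]methyl}-2-[(2-methylpropanoyl)oxy]phenyl)oxiran-2-yl]methyl pentanoate | CCCCC(=O)OC[C@@]1(c2ccc(COCc3ccc(OC)cc3)cc2OC(=O)C(C)C)CO1 | intermediate
20 | [(2R)-2-{4-(hydroxymethyl)-2-[(2-methylpropanoyl)oxy]phenyl}oxiran-2-yl]methyl pentanoate | CCCCC(=O)OC[C@@]1(c2ccc(CO)cc2OC(=O)C(C)C)CO1 | target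

**Totals**
- Total step count: 13.
- Longest linear sequence: 13 steps (1 → 20). Compounds 5, 8, 14 and 18 are bought and used directly.

**Three steps most likely to fail**

**Step 11 (asymmetric epoxidation).**
- Risks: the titanium alkoxide of 16 sits close to an activated aryl ester, so an acyl shift is possible. The twisted ortho-substituted aryl group may erode the ee. Product 17 is a Lewis-acid-sensitive benzylic epoxide.
- Fallback: this gives up directed catalysis for racemic epoxidation plus resolution. It sets out from 16, which is acylated with 18 (Et3N, CH2Cl2, 0 °C) to the allylic pentanoate F3, so that no free OH remains next to the aryl ester. Epoxidation with mCPBA and NaHCO3 in CH2Cl2 at 0 °C to rt gives the racemic epoxide F4. Preparative supercritical-fluid chromatography on an amylose tris(3,5-dimethylphenylcarbamate) phase (CO2/iPrOH) separates the enantiomers. The unwanted (S)-epoxide F5 is set aside, and the (R)-enantiomer is 19, where the fallback comes back to the route. The absolute configuration is assigned by retention-time comparison with a small sample made through steps 11 and 12, or by vibrational circular dichroism. The same column can also polish material of incomplete ee from the main route.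

**Step 5 (aldol condensation).**
- Risks: enolisation of the electron-rich tert-butyl ester by carbonate may be slow. The enolate of 7 may add in Michael fashion to product 10. Compound 10 may polymerise at 85 °C.
- Fallback: this replaces the one-pot condensation by a stoichiometric Mannich methylenation at low temperature. It sets out from 7, which is deprotonated with LiN(iPr)2 in THF at −78 °C. The enolate is trapped with dimethyl(methylidene)ammonium iodide to give the Mannich base F1. MeI in CH2Cl2 at rt converts it into the trimethylammonium iodide F2. Stirring F2 with K2CO3 in CH2Cl2/water at rt expels trimethylamine (E1cB), and the fallback comes back to the route at 10.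

**Step 13 (final PMB removal).**
- Risk: the hydroquinone formed is acidic, so the tertiary benzylic oxirane of the unprotected target may be opened or hydrolysed.
- Fallback: this removes the PMB group before the epoxide exists and carries that carbon as an aldehyde, which also deactivates the benzylic position towards ionisation. It sets out from 15.
  - DDQ in CH2Cl2/water gives the benzylic alcohol F6.
  - MnO2 in CH2Cl2 gives the benzaldehyde F7.
  - HF·pyridine in THF gives the allylic alcohol F8.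
  - The conditions of step 11 give the (S)-epoxy alcohol F9.
  - Compound 18 with Et3N gives the (R)-epoxy ester aldehyde F10.
  - NaBH4 (0.5 equiv) in THF/EtOH at −40 °C reduces only the aldehyde, and the fallback comes back to the route at 20.

**Further compounds**
F1 | step 5 | tert-butyl 3-(dimethylamino)-2-[4-{[(4-methoxybenzyl)oxy]methyl}-2-(tetrahydro-2H-pyran-2-yloxy)phenyl]propanoate | CN(C)CC(C(=O)OC(C)(C)C)c1ccc(COCc2ccc(OC)cc2)cc1OC1CCCCO1
F2 | step 5 | {3-tert-butoxy-2-[4-{[(4-methoxybenzyl)oxy]methyl}-2-(tetrahydro-2H-pyran-2-yloxy)phenyl]-3-oxopropyl}trimethylammonium iodide | C[N+](C)(C)CC(C(=O)OC(C)(C)C)c1ccc(COCc2ccc(OC)cc2)cc1OC1CCCCO1.[I-]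
F3 | step 11 | 2-(4-{[(4-methoxybenzyl)oxy]methyl}-2-[(2-methylpropanoyl)oxy]phenyl)prop-2-en-1-yl pentanoate | CCCCC(=O)OCC(=C)c1ccc(COCc2ccc(OC)cc2)cc1OC(=O)C(C)C
F4 | step 11 | racemic [2-(4-{[(4-methoxybenzyl)oxy]methyl}-2-[(2-methylpropanoyl)oxy]phenyl)oxiran-2-yl]methyl pentanoate | CCCCC(=O)OCC1(c2ccc(COCc3ccc(OC)cc3)cc2OC(=O)C(C)C)CO1
F5 | step 11 | [(2S)-2-(4-{[(4-methoxybenzyl)oxy]methyl}-2-[(2-methylpropanoyl)oxy]phenyl)oxiran-2-yl]methyl pentanoate | CCCCC(=O)OC[C@]1(c2ccc(COCc3ccc(OC)cc3)cc2OC(=O)C(C)C)CO1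
F6 | step 13 | 2-{3-[(tert-butyldiphenylsilyl)oxy]prop-1-en-2-yl}-5-(hydroxymethyl)phenyl 2-methylpropanoate | C=C(CO[Si](c1ccccc1)(c1ccccc1)C(C)(C)C)c1ccc(CO)cc1OC(=O)C(C)C
F7 | step 13 | 2-{3-[(tert-butyldiphenylsilyl)oxy]prop-1-en-2-yl}-5-formylphenyl 2-methylpropanoate | C=C(CO[Si](c1ccccc1)(c1ccccc1)C(C)(C)C)c1ccc(C=O)cc1OC(=O)C(C)C
F8 | step 13 | 5-formyl-2-(3-hydroxyprop-1-en-2-yl)phenyl 2-methylpropanoate | C=C(CO)c1ccc(C=O)cc1OC(=O)C(C)C
F9 | step 13 | 5-formyl-2-[(2S)-2-(hydroxymethyl)oxiran-2-yl]phenyl 2-methylpropanoate | OC[C@@]1(c2ccc(C=O)cc2OC(=O)C(C)C)CO1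
F10 | step 13 | [(2R)-2-{4-formyl-2-[(2-methylpropanoyl)oxy]phenyl}oxiran-2-yl]methyl pentanoate | CCCCC(=O)OC[C@@]1(c2ccc(C=O)cc2OC(=O)C(C)C)CO1
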